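**Retrosynthetic overview**

1. Locants (1H-isochromene core): C1H2–O2–C3(=C4)–C4a(=C5)–C6(=O)–C7(Me)(OH)–C8(O-aroyl)–C8a. Ring A is the carbocycle C4a–C5–C6–C7–C8–C8a; ring B is the pyran O2–C1–C8a–C4a–C4–C3.
2. Last disconnection: acidolysis of two MOM ethers and one tert-butyl ester. Before it, both rings open in one retro-step, ring B at O2–C3 (oxa-conjugate addition) and ring A at C4a–C8a (radical closure), leading to an acyclic oxiranyl diynone: C1–C8a epoxide, C6(=O)–C5≡C4a–C4≡C3–CH=CH–CO2t-Bu.
3. Enabling feature: C8a carries the C1 oxymethylene, so a C8a radical with a metal alkoxide on C1 is what reductive homolysis of a C1–C8a epoxide delivers. C4a is both the β-carbon of the ring A enone and the carbon from which the C4=C3–O2 enol ether of ring B starts, so in the diynone C4a accepts the radical and C3 accepts the freed C1 hydroxyl.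
4. The acyclic chain comes from (E)-2-methylpenta-2,4-dien-1-ol: Sharpless epoxidation sets C7; invertive epoxide opening at C8 by MOM-protected orsellinic acid sets C8 and installs the ester; then C6 oxidation, C5–C3 from 1,4-bis(trimethylsilyl)butadiyne, the acrylate by Sonogashira coupling, and late epoxidation of the vinyl group (C8a=C1).
5. Ring order in the forward sense: ring A (C4a–C8a), then ring B (O2–C3), both in step 13.

Key step: step 13

Assumption: the carbinol carbon that becomes C6 (compounds 14–16) and the oxirane carbon that becomes C8a (compound 18) are carried as epimer mixtures, because both centres are erased later (oxidation in step 11, planar radical in step 13).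

**Route**

Step 1
Reactants: 1 2,4-dihydroxy-6-methylbenzaldehyde
Product: 2 2,4-bis(methoxymethoxy)-6-methylbenzaldehyde
Conditions: NaH, MOMCl, DMF, 0 °C to rt
Reagents that add atoms: chloromethyl methyl ether, COCCl
Why: Williamson etherification of both phenoxides, NaH being needed for the hydrogen-bonded ortho hydroxyl; the acetals are removed at the end by acid together with the tert-butyl ester.

Step 2
Reactants: 2 2,4-bis(methoxymethoxy)-6-methylbenzaldehyde
Product: 3 2,4-bis(methoxymethoxy)-6-methylbenzoic acid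
Conditions: NaClO2, NaH2PO4, 2-methylbut-2-ene, t-BuOH/H2O, rt
Reagents that add atoms: sodium chlorite, [Na+].[O-]Cl=O
Why: Pinnick oxidation should convert the hindered aldehyde into the acid without touching the acetals.

Step 3
Reactants: 4 (E)-3-iodoacrylic acid
Product: 5 tert-butyl (E)-3-iodoacrylate
Conditions: tert-butyl 2,2,2-trichloroacetimidate, BF3·OEt2 (cat.), CH2Cl2/cyclohexane, rt
Reagents that add atoms: tert-butyl 2,2,2-trichloroacetimidate, CC(C)(C)OC(=N)C(Cl)(Cl)Cl
Why: acid-catalysed imidate O-alkylation should give the tert-butyl ester under conditions that leave the (E)-vinyl iodide untouched.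

Step 4
Reactants: 6 acrolein; 7 ethyl 2-(triphenylphosphoranylidene)propanoate
Product: 8 ethyl (2E)-2-methylpenta-2,4-dienoate
Conditions: CH2Cl2, 0 °C to rt
Reagents that add atoms: none
Why: Wittig olefination with the stabilised, α-branched ylide should give the (E)-trisubstituted alkene.

Step 5
Reactants: 8 ethyl (2E)-2-methylpenta-2,4-dienoate
Product: 9 (2E)-2-methylpenta-2,4-dien-1-ol
Conditions: i-Bu2AlH, CH2Cl2, −78 to 0 °C; aq. potassium sodium tartrate
Reagents that add atoms: none
Why: 1,2-reduction of the conjugated ester by the aluminium hydride should give the allylic alcohol needed for hydroxyl-directed epoxidation.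

Step 6
Reactants: 9 (2E)-2-methylpenta-2,4-dien-1-ol
Product: 10 [(2R,3R)-3-ethenyl-2-methyloxiran-2-yl]methanol
Conditions: Ti(OiPr)4 (10 mol%), D-(−)-diisopropyl tartrate (12 mol%), t-BuOOH, 4 Å molecular sieves, CH2Cl2, −20 °C
Reagents that add atoms: tert-butyl hydroperoxide, CC(C)(C)OO
Why: Sharpless asymmetric epoxidation is directed by the hydroxyl to the trisubstituted allylic alkene only, and the D-(−)-tartrate ligand should deliver oxygen to the face that gives the (2R,3R)-epoxide, which fixes the later C7 centre.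

Step 7
Reactants: 10 [(2R,3R)-3-ethenyl-2-methyloxiran-2-yl]methanol; 3 2,4-bis(methoxymethoxy)-6-methylbenzoic acid
Product: 11 (2R,3S)-1,2-dihydroxy-2-methylpent-4-en-3-yl 2,4-bis(methoxymethoxy)-6-methylbenzoate
Conditions: Ti(OiPr)4 (1.5 equiv), CH2Cl2, rt; aq. tartaric acid
Reagents that add atoms: none
Why: the Ti(OiPr)4-mediated opening of a 2,3-epoxy alcohol by a carboxylic acid takes place at C3, here also the allylic carbon, with SN2 inversion, so the later C8 centre is set (3S) and the orsellinate is installed without acylating a hindered alcohol.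

Step 8
Reactants: 11 (2R,3S)-1,2-dihydroxy-2-methylpent-4-en-3-yl 2,4-bis(methoxymethoxy)-6-methylbenzoate
Product: 12 (2S,3S)-2-hydroxy-2-methyl-1-oxopent-4-en-3-yl 2,4-bis(methoxymethoxy)-6-methylbenzoate
Conditions: SO3·pyridine, DMSO, i-Pr2NEt, CH2Cl2, 0 °C
Reagents that add atoms: none
Why: Parikh–Doering oxidation should convert the primary alcohol into the aldehyde while the tertiary hydroxyl stays; the aldehyde has no α-hydrogen and can neither epimerise nor eliminate.

Step 9
Reactants: 12 (2S,3S)-2-hydroxy-2-methyl-1-oxopent-4-en-3-yl 2,4-bis(methoxymethoxy)-6-methylbenzoate; 13 1,4-bis(trimethylsilyl)buta-1,3-diyne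
Product: 14 (3S,4R)-4,5-dihydroxy-4-methyl-9-(trimethylsilyl)non-1-ene-6,8-diyn-3-yl 2,4-bis(methoxymethoxy)-6-methylbenzoate (mixture of C5 epimers)
Conditions: 13, MeLi·LiBr, THF, 0 °C to rt; then 12, −78 °C; aq. NH4Cl
Reagents that add atoms: none
Why: mono-desilylation of 13 by methyllithium gives the lithium diynide, which should add 1,2 to the aldehyde (an excess is used because the tertiary hydroxyl consumes one equivalent); the new carbinol centre is irrelevant because it is oxidised in step 11.

Step 10
Reactants: 14 (3S,4R)-4,5-dihydroxy-4-methyl-9-(trimethylsilyl)non-1-ene-6,8-diyn-3-yl 2,4-bis(methoxymethoxy)-6-methylbenzoate; 5 tert-butyl (E)-3-iodoacrylate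
Product: 16 tert-butyl (2E,9R,10S)-10-{[2,4-bis(methoxymethoxy)-6-methylbenzoyl]oxy}-8,9-dihydroxy-9-methyldodeca-2,11-dien-4,6-diynoate (mixture of C8 epimers), via terminal diyne 15 (not isolated)
Conditions: K2CO3 (cat.), MeOH/THF, 0 °C; then 5, Pd(PPh3)2Cl2 (5 mol%), CuI (10 mol%), i-Pr2NH, THF, degassed, 0 °C to rt
Reagents that add atoms: none
Why: methanolysis removes the alkynyl silyl group and the sensitive terminal diyne is coupled at once with the vinyl iodide by Sonogashira reaction, with retention of the (E) geometry.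

Step 11
Reactants: 16 tert-butyl (2E,9R,10S)-10-{[2,4-bis(methoxymethoxy)-6-methylbenzoyl]oxy}-8,9-dihydroxy-9-methyldodeca-2,11-dien-4,6-diynoate
Product: 17 tert-butyl (2E,9S,10S)-10-{[2,4-bis(methoxymethoxy)-6-methylbenzoyl]oxy}-9-hydroxy-9-methyl-8-oxododeca-2,11-dien-4,6-diynoate
Conditions: Dess–Martin periodinane, CH2Cl2, 0 °C to rt
Reagents that add atoms: none
Why: Dess–Martin oxidation of the secondary propargylic alcohol should give the diynone and converge both carbinol epimers, the tertiary hydroxyl being inert.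

Step 12
Reactants: 17 tert-butyl (2E,9S,10S)-10-{[2,4-bis(methoxymethoxy)-6-methylbenzoyl]oxy}-9-hydroxy-9-methyl-8-oxododeca-2,11-dien-4,6-diynoate
Product: 18 tert-butyl (2E,9S,10S)-10-{[2,4-bis(methoxymethoxy)-6-methylbenzoyl]oxy}-9-hydroxy-9-methyl-10-(oxiran-2-yl)-8-oxodec-2-en-4,6-diynoate (mixture of oxirane epimers)
Conditions: dimethyldioxirane (acetone solution), CH2Cl2, 0 °C to rt
Reagents that add atoms: dimethyldioxirane, CC1(C)OO1
Why: electrophilic epoxidation by the dioxirane under neutral conditions should take the only alkene that is not conjugated to a carbonyl group or an alkyne; the configuration of the new oxirane carbon does not matter because it becomes a planar radical in step 13.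

Step 13
Reactants: 18 tert-butyl (2E,9S,10S)-10-{[2,4-bis(methoxymethoxy)-6-methylbenzoyl]oxy}-9-hydroxy-9-methyl-10-(oxiran-2-yl)-8-oxodec-2-en-4,6-diynoate
Product: 20 (7S,8S,8aS)-3-[(E)-3-(tert-butoxy)-3-oxoprop-1-en-1-yl]-7-hydroxy-7-methyl-6-oxo-6,7,8,8a-tetrahydro-1H-isochromen-8-yl 2,4-bis(methoxymethoxy)-6-methylbenzoate, via hydroxymethyl enynone 19 (not isolated)
Conditions: Cp2TiCl2 (20 mol%), Mn dust, 2,4,6-collidine·HCl, THF, rt, high dilution with slow addition of 18; then DBU, 0 °C
Reagents that add atoms: none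
Why: Proposed new method: Cp2TiCl (trivalent titanium, formed and recycled from Cp2TiCl2 by Mn) should open the terminal epoxide homolytically to the more substituted C8a radical with the oxygen left on C1 as a titanium alkoxide, and this nucleophilic radical should add to C4a, the β-carbon of the C6 ynone, so that ring A closes in a 6-endo-dig radical mode; the resulting α-keto vinyl radical at C5 is reduced and protonated by collidinium to enone 19, the closest known reaction type being the titanocene-mediated epoxide-opening radical cyclization onto alkynes and unsaturated carbonyl compounds combined with the polarity-controlled 6-endo closure of alkyl radicals onto in-chain enones, whereas an in-chain ynone acceptor in this mode is not documented. Ring B then closes in the same flask by base-catalysed 6-endo-dig oxa-conjugate (1,6-) addition of the C1 hydroxyl to C3 of the enynone, the non-aromatic counterpart of the alkynyl-to-pyran cycloisomerization used for azaphilone cores. C8a is the only new stereocentre: it is planar in the radical, so both oxirane epimers converge, and a chair-like transition state with the C7 methyl and the C8 aroyloxy group pseudo-equatorial should place the C1 oxymethylene pseudo-equatorial too, trans to the C8 oxygen (8aS), which is also the more stable epimer should the γ-position equilibrate under DBU. The step needs 6-endo over 5-exo attack (secured by polarity, attack at the α-carbon C5 being mismatched for a nucleophilic radical), cyclization faster than capture of the C8a radical by a second titanium centre followed by β-elimination (secured by catalytic titanium and high dilution), and O2 attack at C3 instead of C4 (secured by the through-conjugation of C3 with the C6 ketone, which makes the pyran the stabilised vinylogous ester).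

Step 14
Reactants: 20 (7S,8S,8aS)-3-[(E)-3-(tert-butoxy)-3-oxoprop-1-en-1-yl]-7-hydroxy-7-methyl-6-oxo-6,7,8,8a-tetrahydro-1H-isochromen-8-yl 2,4-bis(methoxymethoxy)-6-methylbenzoate
Product: 21 Pinophilin G, (2E)-3-[(7S,8S,8aS)-8-[(2,4-dihydroxy-6-methylbenzoyl)oxy]-7-hydroxy-7-methyl-6-oxo-6,7,8,8a-tetrahydro-1H-isochromen-3-yl]prop-2-enoic acid
Conditions: CF3CO2H/CH2Cl2, H2O (few equiv), 0 °C to rt
Reagents that add atoms: none
Why: acidolysis should remove both methoxymethyl acetals and the tert-butyl ester in one operation, the vinylogous ester of ring B and the hindered C8 ester being expected to survive; no stereocentre is touched.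

**Compound list**

1 | 2,4-dihydroxy-6-methylbenzaldehyde | Cc1cc(O)cc(O)c1C=O | starting material
2 | 2,4-bis(methoxymethoxy)-6-methylbenzaldehyde | Cc1cc(OCOC)cc(OCOC)c1C=O | intermediate
3 | 2,4-bis(methoxymethoxy)-6-methylbenzoic acid | Cc1cc(OCOC)cc(OCOC)c1C(=O)O | intermediate
4 | (E)-3-iodoacrylic acid | OC(=O)/C=C/I | starting material
5 | tert-butyl (E)-3-iodoacrylate | CC(C)(C)OC(=O)/C=C/I | intermediate
6 | acrolein | C=CC=O | starting material
7 | ethyl 2-(triphenylphosphoranylidene)propanoate | CCOC(=O)C(C)=P(c1ccccc1)(c1ccccc1)c1ccccc1 | starting material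
8 | ethyl (2E)-2-methylpenta-2,4-dienoate | CCOC(=O)/C(C)=C/C=C | intermediate
9 | (2E)-2-methylpenta-2,4-dien-1-ol | OC/C(C)=C/C=C | intermediate
10 | [(2R,3R)-3-ethenyl-2-methyloxiran-2-yl]methanol | OC[C@@]1(C)O[C@@H]1C=C | intermediate
11 | (2R,3S)-1,2-dihydroxy-2-methylpent-4-en-3-yl 2,4-bis(methoxymethoxy)-6-methylbenzoate | C=C[C@H](OC(=O)c1c(C)cc(OCOC)cc1OCOC)[C@](C)(O)CO | intermediate
12 | (2S,3S)-2-hydroxy-2-methyl-1-oxopent-4-en-3-yl 2,4-bis(methoxymethoxy)-6-methylbenzoate | C=C[C@H](OC(=O)c1c(C)cc(OCOC)cc1OCOC)[C@](C)(O)C=O | intermediate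
13 | 1,4-bis(trimethylsilyl)buta-1,3-diyne | C[Si](C)(C)C#CC#C[Si](C)(C)C | starting material
14 | (3S,4R)-4,5-dihydroxy-4-methyl-9-(trimethylsilyl)non-1-ene-6,8-diyn-3-yl 2,4-bis(methoxymethoxy)-6-methylbenzoate, C5 epimers | C=C[C@H](OC(=O)c1c(C)cc(OCOC)cc1OCOC)[C@](C)(O)C(O)C#CC#C[Si](C)(C)C | intermediate
15 | (3S,4R)-4,5-dihydroxy-4-methylnon-1-ene-6,8-diyn-3-yl 2,4-bis(methoxymethoxy)-6-methylbenzoate, C5 epimers | C=C[C@H](OC(=O)c1c(C)cc(OCOC)cc1OCOC)[C@](C)(O)C(O)C#CC#C | intermediate
16 | tert-butyl (2E,9R,10S)-10-{[2,4-bis(methoxymethoxy)-6-methylbenzoyl]oxy}-8,9-dihydroxy-9-methyldodeca-2,11-dien-4,6-diynoate, C8 epimers | C=C[C@H](OC(=O)c1c(C)cc(OCOC)cc1OCOC)[C@](C)(O)C(O)C#CC#C/C=C/C(=O)OC(C)(C)C | intermediate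
17 | tert-butyl (2E,9S,10S)-10-{[2,4-bis(methoxymethoxy)-6-methylbenzoyl]oxy}-9-hydroxy-9-methyl-8-oxododeca-2,11-dien-4,6-diynoate | C=C[C@H](OC(=O)c1c(C)cc(OCOC)cc1OCOC)[C@](C)(O)C(=O)C#CC#C/C=C/C(=O)OC(C)(C)C | intermediate
18 | tert-butyl (2E,9S,10S)-10-{[2,4-bis(methoxymethoxy)-6-methylbenzoyl]oxy}-9-hydroxy-9-methyl-10-(oxiran-2-yl)-8-oxodec-2-en-4,6-diynoate, oxirane epimers | C1OC1[C@H](OC(=O)c2c(C)cc(OCOC)cc2OCOC)[C@](C)(O)C(=O)C#CC#C/C=C/C(=O)OC(C)(C)C | intermediate
19 | tert-butyl (2E)-5-[(4S,5S,6S)-5-{[2,4-bis(methoxymethoxy)-6-methylbenzoyl]oxy}-4-hydroxy-6-(hydroxymethyl)-4-methyl-3-oxocyclohex-1-en-1-yl]pent-2-en-4-ynoate | Cc1cc(OCOC)cc(OCOC)c1C(=O)O[C@H]1[C@H](CO)C(C#C/C=C/C(=O)OC(C)(C)C)=CC(=O)[C@@]1(C)O | intermediate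
20 | (7S,8S,8aS)-3-[(E)-3-(tert-butoxy)-3-oxoprop-1-en-1-yl]-7-hydroxy-7-methyl-6-oxo-6,7,8,8a-tetrahydro-1H-isochromen-8-yl 2,4-bis(methoxymethoxy)-6-methylbenzoate | Cc1cc(OCOC)cc(OCOC)c1C(=O)O[C@H]1[C@@H]2COC(/C=C/C(=O)OC(C)(C)C)=CC2=CC(=O)[C@@]1(C)O | intermediate
21 | Pinophilin G | Cc1cc(O)cc(O)c1C(=O)O[C@H]1[C@@H]2COC(/C=C/C(=O)O)=CC2=CC(=O)[C@@]1(C)O | target

**Step count**

Total: 14 steps. Longest linear sequence: 11 steps (steps 4 to 14, from acrolein); steps 1–2 and step 3 are side branches.

**Three steps most likely to fail**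

Step 13 (proposed new method). The radical at C8a may be captured by a second titanium centre before it cyclises, followed by β-elimination of the C8 aroyloxy or the C1 titanoxy group. The diynone may be reduced by the low-valent metal. The closure may go 5-exo. Base may cause γ-deprotonation at C8a and loss of the C8 ester. The fallback uses known chemistry, sets out from 17 and comes back at 19. Compound 17 is dihydroxylated at the terminal alkene (OsO4 cat., N-methylmorpholine N-oxide, acetone/H2O) to terminal diol F1, which 1,1'-thiocarbonyldiimidazole in THF converts into cyclic thionocarbonate F2. Bu3SnH with AIBN in benzene at 80 °C under high dilution then generates the same C8a radical by Barton–McCombie fragmentation of the secondary C–O bond, with no low-valent metal present. After 6-endo closure and hydrogen transfer from the stannane this should give stannyl thiocarbonate F3, whose hydrolysis on work-up releases 19. DBU then closes ring B to 20 as in step 13.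

Step 7. The hindered carboxylate may be delivered too slowly, so that attack at the vinyl terminus (SN2′), ionisation of the allylic C–O bond with loss of stereospecificity, or opening by isopropoxide take over. The fallback makes the C8 ester by O-acylation of a preformed C8 hydroxyl, sets out from 10 and comes back at 11. Compound 10 is opened under the same titanium-mediated, invertive conditions by benzoic acid, a small acid for which this opening is established, to (2R,3S)-1,2-dihydroxy-2-methylpent-4-en-3-yl benzoate F4. Methanolysis (K2CO3, MeOH) gives (2R,3S)-2-methylpent-4-ene-1,2,3-triol F5. The primary hydroxyl is silylated (TBSCl, imidazole) to silyl ether F6. The secondary hydroxyl is acylated with retention by 2,4-bis(methoxymethoxy)-6-methylbenzoyl chloride F7 (from 3 and 1-chloro-N,N,2-trimethylprop-1-en-1-amine; Et3N, DMAP) to silyl-protected ester F8. HF·pyridine then removes the silyl group to give 11.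

Step 14. The methoxymethyl cation or formaldehyde released under protic acid may alkylate the electron-rich resorcinol ring; the acyl group may migrate from O8 to O7; the enol ether of ring B may be hydrated. The fallback replaces Brønsted acidolysis by silyl transfer, sets out from 20 and comes back at 21. TMSOTf with 2,2'-bipyridyl in CH2Cl2 at 0 °C should exchange the two aryl methoxymethyl acetals and the tert-butyl ester for trimethylsilyl groups under buffered, non-protic conditions, and silylate the tertiary hydroxyl, giving tetrakis(trimethylsilyl) derivative F9. Aqueous citric acid in THF then hydrolyses F9 to 21.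

**Further compounds**

F1 | step 13 | tert-butyl (2E,9S,10S)-10-{[2,4-bis(methoxymethoxy)-6-methylbenzoyl]oxy}-9,11,12-trihydroxy-9-methyl-8-oxododec-2-en-4,6-diynoate, C11 epimers | OCC(O)[C@H](OC(=O)c1c(C)cc(OCOC)cc1OCOC)[C@](C)(O)C(=O)C#CC#C/C=C/C(=O)OC(C)(C)C
F2 | step 13 | tert-butyl (2E,9S,10S)-10-{[2,4-bis(methoxymethoxy)-6-methylbenzoyl]oxy}-9-hydroxy-9-methyl-8-oxo-10-(2-thioxo-1,3-dioxolan-4-yl)dec-2-en-4,6-diynoate | S=C1OCC(O1)[C@H](OC(=O)c2c(C)cc(OCOC)cc2OCOC)[C@](C)(O)C(=O)C#CC#C/C=C/C(=O)OC(C)(C)C
F3 | step 13 | tert-butyl (2E)-5-[(4S,5S,6S)-5-{[2,4-bis(methoxymethoxy)-6-methylbenzoyl]oxy}-4-hydroxy-4-methyl-3-oxo-6-[({[(tributylstannyl)sulfanyl]carbonyl}oxy)methyl]cyclohex-1-en-1-yl]pent-2-en-4-ynoate | Cc1cc(OCOC)cc(OCOC)c1C(=O)O[C@H]1[C@H](COC(=O)S[Sn](CCCC)(CCCC)CCCC)C(C#C/C=C/C(=O)OC(C)(C)C)=CC(=O)[C@@]1(C)O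
F4 | step 7 | (2R,3S)-1,2-dihydroxy-2-methylpent-4-en-3-yl benzoate | C=C[C@H](OC(=O)c1ccccc1)[C@](C)(O)CO
F5 | step 7 | (2R,3S)-2-methylpent-4-ene-1,2,3-triol | C=C[C@H](O)[C@](C)(O)CO
F6 | step 7 | (2R,3S)-1-[(tert-butyldimethylsilyl)oxy]-2-methylpent-4-ene-2,3-diol | C=C[C@H](O)[C@](C)(O)CO[Si](C)(C)C(C)(C)C
F7 | step 7 | 2,4-bis(methoxymethoxy)-6-methylbenzoyl chloride | Cc1cc(OCOC)cc(OCOC)c1C(Cl)=O
F8 | step 7 | (2R,3S)-1-[(tert-butyldimethylsilyl)oxy]-2-hydroxy-2-methylpent-4-en-3-yl 2,4-bis(methoxymethoxy)-6-methylbenzoate | C=C[C@H](OC(=O)c1c(C)cc(OCOC)cc1OCOC)[C@](C)(O)CO[Si](C)(C)C(C)(C)C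
F9 | step 14 | trimethylsilyl (2E)-3-[(7S,8S,8aS)-8-{[2,4-bis(trimethylsilyloxy)-6-methylbenzoyl]oxy}-7-methyl-6-oxo-7-(trimethylsilyloxy)-6,7,8,8a-tetrahydro-1H-isochromen-3-yl]prop-2-enoate | Cc1cc(O[Si](C)(C)C)cc(O[Si](C)(C)C)c1C(=O)O[C@H]1[C@@H]2COC(/C=C/C(=O)O[Si](C)(C)C)=CC2=CC(=O)[C@@]1(C)O[Si](C)(C)C
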